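**Retrosynthetic overview**

1. The strategy rests on ring A (C2–C7; chain numbered C1 benzylic to C15): the C6 bromide sits next to quaternary C7 (methyl cis to Br, chain carbon C8 trans) and the C2=C3 alkene carries the C3 methyl. Ring A is made first, by an enantioselective Diels–Alder reaction of an (E)-1-silyloxy-2-methylbutadiene with (E)-3-bromo-2-methylpropenal (bonds C2–C7 and C5–C6).
2. The formyl carbon (C8) is methylenated; C9–C10 is made by B-alkyl Suzuki coupling with an (E)-alkenyl iodide C10–C15 whose C14 carbinol comes from a CBS reduction.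
3. C10–Br/C11–OH: Shi epoxidation of the (E)-C10=C11 alkene at the ring A enone stage, then SN2 opening by bromide at C10.
4. C1–C2: enone → conjugate reduction/enol triflate → Negishi coupling with the benzylzinc reagent from methyl 4-hydroxy-3-methylbenzoate (the arene ring is bought).
5. The 15-membered lactone is the last ring closed (macrolactonisation at O–C14); the tertiary C15 bromide follows by Markovnikov radical hydrobromination of an isopropenyl group, then desilylation.

Key step: step 3

Remark (assumption): positions are numbered C1 (benzylic CH2) to C15 (CMe2Br), ring A = C2–C7; both antipodes of the oxazaborolidine catalysts and of the fructose-derived ketone catalyst are taken as purchasable.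

**Route**

Step 1
Reactants: 1 (E)-2-methylbut-2-enal (tiglic aldehyde)
Product: 2 (E)-triisopropyl(2-methylbuta-1,3-dienyloxy)silane
Conditions: i-Pr3SiOTf, Et3N, Et2O, 0 °C → rt
Reagents that add atoms: triisopropylsilyl trifluoromethanesulfonate, CC(C)[Si](OS(=O)(=O)C(F)(F)F)(C(C)C)C(C)C
Why: O-silylation of the enal makes the γ-methyl protons removable by Et3N (vinylogous silyl enol ether formation), and the s-trans enal should give the (1E)-dienol ether with oxygen on the outside of the s-cis diene; the bulky triisopropylsilyl group is chosen to resist silyl transfer under the strong Lewis acid of step 3.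

Step 2
Reactants: 3 methacrolein
Product: 5 (E)-3-bromo-2-methylprop-2-enal, via 2,3-dibromo-2-methylpropanal 4 (not isolated)
Conditions: Br2, CH2Cl2, −78 → 0 °C; then Et3N, 0 °C → rt
Reagents that add atoms: bromine, BrBr
Why: Bromine addition to the enal followed by E2 loss of HBr (the α-carbon has no hydrogen, so the α-bromide leaves with a C3 proton) is the standard bromination–dehydrobromination route to β-bromo enals, and the E isomer (Br trans to formyl) is the thermodynamically favoured one.

Step 3
Reactants: 2 (E)-triisopropyl(2-methylbuta-1,3-dienyloxy)silane, 5 (E)-3-bromo-2-methylprop-2-enal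
Product: 6 (1R,2S,6S)-6-bromo-1,3-dimethyl-2-(triisopropylsilyloxy)cyclohex-3-ene-1-carbaldehyde
Conditions: (R)-1-(2-methylphenyl)-3,3-diphenyltetrahydro-1H,3H-pyrrolo[1,2-c][1,3,2]oxazaborole (20 mol %), HN(SO2CF3)2 (17 mol %), CH2Cl2, −78 °C
Reagents that add atoms: none
Why: The protonated oxazaborolidine binds the formyl oxygen of 5 (s-trans enal, formyl C–H···O contact) and lowers its LUMO, so that the electron-rich diene 2 adds in a concerted, asynchronous, suprafacial [4+2] cycloaddition; the closest known reaction type is the oxazaborolidinium-catalysed Diels–Alder reaction of 2-substituted and 2,3-disubstituted acroleins with 1-silyloxydienes. Ring A closes by intermolecular [4+2] cycloaddition: C5–C6 (unsubstituted diene terminus to the bromine-bearing β-carbon) and C2–C7 (oxygenated terminus to the α-carbon) form in one event, with the regiochemistry imposed by the 1-silyloxy group (largest HOMO coefficient at the remote terminus). The C6/C7 relationship (Br cis to the C7 methyl, trans to formyl C8) copies the E geometry of 5; the absolute configuration is set by the catalyst, the (R)-antipode being predicted by the accepted binding model to expose the enal face that leads to the configuration that is 6S,7S in the target (the other antipode is used if the sense proves opposite); C2 should form with silyloxy cis to formyl through the endo transition state. The step needs regio-, enantio- and periselectivity: low temperature and the concerted path should suppress stepwise conjugate addition–bromide elimination at C6 and Mukaiyama-type attack at the formyl group, the bulky silyl group slows silyl transfer to triflimide (which would release an achiral silyl Lewis acid), and the quaternary α-carbon of 6 prevents loss of HBr. Either C2 epimer is usable, because C2 becomes a carbonyl carbon in step 12.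

Step 4
Reactants: 6 (1R,2S,6S)-6-bromo-1,3-dimethyl-2-(triisopropylsilyloxy)cyclohex-3-ene-1-carbaldehyde
Product: 7 vinyl compound (formyl of 6 converted into CH=CH2, C8=C9)
Conditions: Ph3PCH3Br, KN(SiMe3)2, THF, 0 °C; then 6, −78 → 0 °C
Reagents that add atoms: methyltriphenylphosphonium bromide, C[P+](c1ccccc1)(c1ccccc1)c1ccccc1.[Br-]
Why: Wittig methylenation of a non-enolisable aldehyde works even at a neopentyl centre and the oxaphosphetane collapses faster than any base-induced loss of HBr, so C6 and C7 are untouched and C8 becomes the vinyl group needed for the sp3–sp2 coupling.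

Step 5
Reactants: 7 vinyl compound
Product: 8 ring A allylic alcohol (C2–OH cis to vinyl, C3=C4, C6–Br cis to the C7 methyl)
Conditions: 48% aq. HF, MeCN, 0 °C → rt
Reagents that add atoms: none
Why: Acidic fluoride cleaves the secondary silyl ether without forming the free C2 alkoxide, which under basic fluoride could undergo Grob fragmentation across C2–C7 with loss of the C6 bromide.

Step 6
Reactants: 9 pent-4-ynoic acid
Product: 11 N-methoxy-N-methylpent-4-ynamide, via pent-4-ynoyl imidazolide 10 (not isolated)
Conditions: 1,1′-carbonyldiimidazole, CH2Cl2, rt; then MeNHOMe·HCl, rt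
Reagents that add atoms: 1,1′-carbonyldiimidazole (imidazole unit of 10 only), O=C(n1ccnc1)n1ccnc1; N,O-dimethylhydroxylamine hydrochloride, CNOC.Cl
Why: Activation of the acid as its imidazolide and aminolysis is a standard Weinreb amide synthesis that tolerates the terminal alkyne.

Step 7
Reactants: 11 N-methoxy-N-methylpent-4-ynamide
Product: 12 2-methylhept-1-en-6-yn-3-one
Conditions: CH2=C(CH3)MgBr (2.5 equiv), THF, −20 → 0 °C; cold aq. NH4Cl
Reagents that add atoms: isopropenylmagnesium bromide, C=C(C)[Mg]Br
Why: Grignard addition to the Weinreb amide stops at the chelated tetrahedral intermediate, so the isopropenyl ketone is released only on cold work-up (the excess reagent allows for deprotonation of the alkyne).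

Step 8
Reactants: 12 2-methylhept-1-en-6-yn-3-one
Product: 13 (S)-2-methylhept-1-en-6-yn-3-ol
Conditions: (R)-1-methyl-3,3-diphenyltetrahydro-1H,3H-pyrrolo[1,2-c][1,3,2]oxazaborole (15 mol %), catecholborane, toluene, −78 °C
Reagents that add atoms: none
Why: Corey–Bakshi–Shibata reduction, in which the α-branched alkenyl group acts as the large substituent so that the (R)-catalyst should deliver hydride to the face giving the (S)-allylic alcohol (future C14); catecholborane at −78 °C does not hydroborate the alkyne or the alkene.

Step 9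
Reactants: 13 (S)-2-methylhept-1-en-6-yn-3-ol
Product: 15 (S,E)-7-iodo-2,6-dimethylhepta-1,6-dien-3-ol, via alkenylalane 14 (not isolated)
Conditions: Me3Al (3 equiv), Cp2ZrCl2 (bis(cyclopentadienyl)zirconium dichloride, 0.25 equiv), CH2Cl2, 0 °C → rt; then I2, THF, −30 → 0 °C
Reagents that add atoms: trimethylaluminium, C[Al](C)C; iodine, II
Why: Zirconium-catalysed carboalumination (Negishi) adds methyl and aluminium syn across the terminal alkyne with methyl on the internal carbon, and iodinolysis with retention gives the (E)-2-methylalkenyl iodide that fixes the later C10=C11 geometry; the hydroxyl is carried as its aluminium alkoxide and the 1,1-disubstituted alkene does not react.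

Step 10
Reactants: 15 (S,E)-7-iodo-2,6-dimethylhepta-1,6-dien-3-ol
Product: 16 (S,E)-triethyl(7-iodo-2,6-dimethylhepta-1,6-dien-3-yloxy)silane
Conditions: Et3SiCl, imidazole, CH2Cl2, 0 °C → rt
Reagents that add atoms: chlorotriethylsilane, CC[Si](Cl)(CC)CC
Why: Standard silylation of a secondary alcohol; unlike an allylic ester the silyl ether is not ionised by palladium, it survives the later oxidation and basic steps, and mild acid removes it in the presence of the aryl silyl ether.

Step 11
Reactants: 8 ring A allylic alcohol, 16 (S,E)-triethyl(7-iodo-2,6-dimethylhepta-1,6-dien-3-yloxy)silane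
Product: 18 coupled allylic alcohol (ring A of 8 bearing the C8–C15 chain; 10E; 14S), via alkylborane 17 (not isolated)
Conditions: 8, 9-BBN (2.5 equiv), THF, 0 °C → rt; then 16, Pd(dppf)Cl2 ([1,1′-bis(diphenylphosphino)ferrocene]palladium dichloride, 5 mol %), AsPh3, Cs2CO3, DMF/H2O, rt
Reagents that add atoms: 9-borabicyclo[3.3.1]nonane (boron unit of 17 only), B1C2CCCC1CCC2
Why: 9-BBN hydroborates only the monosubstituted vinyl group (boron at C9; the hydroxyl is carried as its borinate), and the B-alkyl Suzuki–Miyaura coupling forms C9–C10 with retention of the alkenyl iodide geometry while the unactivated secondary bromide is inert to palladium at room temperature.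

Step 12
Reactants: 18 coupled allylic alcohol
Product: 19 ring A enone (C2=O, C3=C4)
Conditions: Dess–Martin periodinane, NaHCO3, CH2Cl2, 0 °C → rt
Reagents that add atoms: none
Why: Dess–Martin oxidation of the allylic alcohol under buffered conditions gives the enone without touching the silyl ether, the bromide or the isolated alkenes, and it erases the temporary C2 stereocentre.

Step 13
Reactants: 19 ring A enone
Product: 20 (10S,11S)-epoxide
Conditions: 1,2:4,5-di-O-isopropylidene-β-L-erythro-2,3-hexodiulo-2,6-pyranose (enantiomer of the Shi ketone, 30 mol %), KHSO5 (as 2KHSO5·KHSO4·K2SO4, 1.4 equiv), K2CO3, Bu4NHSO4, MeCN/CH2(OMe)2/aq. Na2B4O7 buffer, 0 °C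
Reagents that add atoms: potassium peroxymonosulfate, [K+].[O-]S(=O)(=O)OO
Why: Shi epoxidation, in which the chiral dioxirane attacks the electron-rich trisubstituted (E)-C10=C11 alkene through the spiro transition state so that the L-fructose-derived ketone should give the (10S,11S)-epoxide under reagent control, while the conjugated enone alkene and the 1,1-disubstituted alkene next to the silyloxy group react much more slowly.

Step 14
Reactants: 20 (10S,11S)-epoxide
Product: 21 (10R,11S)-bromohydrin (C10–Br, C11–OH)
Conditions: Li2NiBr4 (from LiBr and NiBr2, THF), 0 °C → rt; aq. pH 7 buffer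
Reagents that add atoms: dilithium tetrabromonickelate, [Li+].[Li+].[Ni+2].[Br-].[Br-].[Br-].[Br-]
Why: The soft bromide of Li2NiBr4 opens the trisubstituted epoxide in SN2 fashion at the less substituted carbon C10 with inversion, giving the (10R)-bromide and leaving the tertiary C11–O bond (11S) intact.

Step 15
Reactants: 21 (10R,11S)-bromohydrin
Product: 22 11-O-triethylsilyl bromohydrin
Conditions: Et3SiOTf, 2,6-lutidine, CH2Cl2, −78 °C
Reagents that add atoms: triethylsilyl trifluoromethanesulfonate, CC[Si](CC)(CC)OS(=O)(=O)C(F)(F)F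
Why: Silyl triflate with 2,6-lutidine silylates the hindered tertiary alcohol at low temperature, so that later basic reagents cannot close the bromohydrin back to the epoxide.

Step 16
Reactants: 22 11-O-triethylsilyl bromohydrin
Product: 24 ring A enol triflate (C2–OTf; C2=C3), via lithium enolate 23 (not isolated)
Conditions: LiBH(s-Bu)3 (1.1 equiv), THF, −78 °C; then N-(5-chloropyridin-2-yl)-N-(trifluoromethylsulfonyl)trifluoromethanesulfonamide, −78 → 0 °C
Reagents that add atoms: lithium tri-sec-butylborohydride (lithium of 23 only), [Li+].CCC(C)[BH-](C(C)CC)C(C)CC; N-(5-chloropyridin-2-yl)-N-(trifluoromethylsulfonyl)trifluoromethanesulfonamide, O=S(=O)(N(c1ccc(Cl)cn1)S(=O)(=O)C(F)(F)F)C(F)(F)F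
Why: The hindered hydride adds 1,4 to the β-unsubstituted enone (the carbonyl is shielded by quaternary C7), and O-triflation of the regiodefined enolate fixes the tetrasubstituted C2=C3 double bond (reductive enol triflate formation).

Step 17
Reactants: 25 methyl 4-hydroxy-3-methylbenzoate
Product: 26 methyl 3-methyl-4-(triisopropylsilyloxy)benzoate
Conditions: i-Pr3SiCl, imidazole, DMF, rt
Reagents that add atoms: chlorotriisopropylsilane, CC(C)[Si](Cl)(C(C)C)C(C)C
Why: Standard phenol silylation; the bulky aryl silyl ether withstands radical bromination, organozinc formation and mild acid, and is removed by fluoride at the end.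

Step 18
Reactants: 26 methyl 3-methyl-4-(triisopropylsilyloxy)benzoate
Product: 27 methyl 3-(bromomethyl)-4-(triisopropylsilyloxy)benzoate
Conditions: N-bromosuccinimide, azobisisobutyronitrile (cat.), PhCF3, 80 °C
Reagents that add atoms: N-bromosuccinimide, O=C1CCC(=O)N1Br
Why: Wohl–Ziegler radical bromination is selective for the benzylic methyl group in a non-polar solvent, the ester deactivating the ring toward ionic bromination.

Step 19
Reactants: 27 methyl 3-(bromomethyl)-4-(triisopropylsilyloxy)benzoate, 24 ring A enol triflate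
Product: 29 C1-benzylated ring A methyl ester, via benzylzinc bromide 28 (not isolated)
Conditions: 27, Zn dust, LiCl, THF, 0 → 25 °C; then 24, Pd(OAc)2 (5 mol %), 2-dicyclohexylphosphino-2′,6′-dimethoxybiphenyl (10 mol %), THF, 25–40 °C
Reagents that add atoms: zinc (zinc of 28 only), [Zn]
Why: Zinc inserts into the benzylic C–Br bond, and Negishi coupling of the benzylzinc bromide with the hindered enol triflate (the 2,6,6-trisubstituted cyclohexenyl triflate type known to cross-couple) forms C1–C2 while the ester, the silyl ethers and the secondary alkyl bromides are tolerated.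

Step 20
Reactants: 29 C1-benzylated ring A methyl ester
Product: 30 carboxylic acid
Conditions: Me3SnOH, ClCH2CH2Cl, 80 °C; dilute HCl wash
Reagents that add atoms: trimethyltin hydroxide, C[Sn](C)(C)O
Why: Trimethyltin hydroxide cleaves the methyl ester by a mild, essentially neutral hydrolysis that spares the base-labile aryl silyl ether, the silyl-protected bromohydrin and the alkyl bromides.

Step 21
Reactants: 30 carboxylic acid
Product: 31 seco acid (free C14–OH)
Conditions: pyridinium p-toluenesulfonate (cat.), MeOH/CH2Cl2, 0 °C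
Reagents that add atoms: none
Why: Acid-catalysed methanolysis removes the unhindered secondary triethylsilyl ether much faster than the hindered tertiary one and does not touch the acid-stable aryl silyl ether, so only the C14 hydroxyl is freed.

Step 22
Reactants: 31 seco acid
Product: 33 macrolactone (15-membered; C14 isopropenyl), via mixed anhydride 32 (not isolated)
Conditions: 2-methyl-6-nitrobenzoic anhydride, 4-(dimethylamino)pyridine, CH2Cl2 (1 mM, slow addition of 31), rt
Reagents that add atoms: 2-methyl-6-nitrobenzoic anhydride (aroyl unit of 32 only), Cc1cccc([N+](=O)[O-])c1C(=O)OC(=O)c1c(C)cccc1[N+](=O)[O-]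
Why: Shiina macrolactonisation, in which the mixed anhydride is activated by 4-(dimethylamino)pyridine and captured at high dilution by the only free hydroxyl (C14), closing the 15-membered lactone with retention at C14 under conditions mild enough for the protected bromohydrin.

Step 23
Reactants: 33 macrolactone
Product: 34 bis-silyl bromophycolide A (C15–Br)
Conditions: Co(acac)2 (cobalt bis(acetylacetonate)), t-BuOOH, Et3SiH, TsBr, n-PrOH/CH2Cl2, rt
Reagents that add atoms: p-toluenesulfonyl bromide, Cc1ccc(cc1)S(=O)(=O)Br
Why: Hydrogen-atom transfer from a cobalt hydride to the 1,1-disubstituted alkene gives the tertiary C15 radical, which abstracts bromine from the sulfonyl bromide (Markovnikov radical hydrobromination, known for 2-methylallyl aroates); the tetrasubstituted ring alkene is inert and C14 is not involved.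

Step 24
Reactants: 34 bis-silyl bromophycolide A
Product: 35 bromophycolide A
Conditions: Bu4NF/AcOH (1:1), THF, 0 °C → rt
Reagents that add atoms: none
Why: Acetic acid-buffered fluoride cleaves the aryl and the tertiary silyl ethers without forming an alkoxide that could close the bromohydrin to an epoxide and without a base strong enough to eliminate the tertiary bromide.

**Compound list**

1 | (E)-2-methylbut-2-enal (tiglic aldehyde) | C/C=C(\C)C=O | starting material
2 | (E)-triisopropyl(2-methylbuta-1,3-dienyloxy)silane | C=C/C(C)=C/O[Si](C(C)C)(C(C)C)C(C)C | intermediate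
3 | methacrolein | C=C(C)C=O | starting material
4 | 2,3-dibromo-2-methylpropanal | O=CC(C)(Br)CBr | intermediate
5 | (E)-3-bromo-2-methylprop-2-enal | O=C/C(C)=C/Br | intermediate
6 | (1R,2S,6S)-6-bromo-1,3-dimethyl-2-(triisopropylsilyloxy)cyclohex-3-ene-1-carbaldehyde (Br cis to the quaternary methyl, silyloxy cis to formyl) | O=C[C@]1(C)[C@@H](Br)CC=C(C)[C@@H]1O[Si](C(C)C)(C(C)C)C(C)C | intermediate
7 | vinyl compound: 6-bromo-1,3-dimethyl-2-(triisopropylsilyloxy)-1-vinylcyclohex-3-ene, configuration as in 6 | C=C[C@]1(C)[C@@H](Br)CC=C(C)[C@@H]1O[Si](C(C)C)(C(C)C)C(C)C | intermediate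
8 | ring A allylic alcohol: 6-bromo-1,3-dimethyl-1-vinylcyclohex-3-en-2-ol (numbering as 6; OH cis to vinyl, Br cis to methyl) | C=C[C@]1(C)[C@@H](Br)CC=C(C)[C@@H]1O | intermediate
9 | pent-4-ynoic acid | C#CCCC(=O)O | starting material
10 | 1-(pent-4-ynoyl)imidazole | C#CCCC(=O)n1ccnc1 | intermediate
11 | N-methoxy-N-methylpent-4-ynamide | C#CCCC(=O)N(C)OC | intermediate
12 | 2-methylhept-1-en-6-yn-3-one | C#CCCC(=O)C(C)=C | intermediate
13 | (S)-2-methylhept-1-en-6-yn-3-ol | O[C@H](C(C)=C)CCC#C | intermediate
14 | (E)-alkenyldimethylalane of 13 (O-dimethylaluminium alkoxide) | C[Al](C)/C=C(\C)CC[C@H](O[Al](C)C)C(C)=C | intermediate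
15 | (S,E)-7-iodo-2,6-dimethylhepta-1,6-dien-3-ol | O[C@H](C(C)=C)CC/C(C)=C/I | intermediate
16 | (S,E)-triethyl(7-iodo-2,6-dimethylhepta-1,6-dien-3-yloxy)silane | CC[Si](CC)(CC)O[C@H](C(C)=C)CC/C(C)=C/I | intermediate
17 | B-alkyl-9-BBN from 8 (boron on C9) | C(CB2C3CCCC2CCC3)[C@]1(C)[C@@H](Br)CC=C(C)[C@@H]1O | intermediate
18 | coupled allylic alcohol: ring A alcohol with C7–CH2CH2–CH=C(CH3)–CH2CH2–CH(OSiEt3)–C(CH3)=CH2; 10E, 14S | C(C/C=C(\C)CC[C@H](O[Si](CC)(CC)CC)C(C)=C)[C@]1(C)[C@@H](Br)CC=C(C)[C@@H]1O | intermediate
19 | ring A enone (C2 ketone of 18) | C(C/C=C(\C)CC[C@H](O[Si](CC)(CC)CC)C(C)=C)[C@]1(C)[C@@H](Br)CC=C(C)C1=O | intermediate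
20 | (10S,11S)-10,11-epoxide of 19 | C(C[C@@H]2O[C@@]2(C)CC[C@H](O[Si](CC)(CC)CC)C(C)=C)[C@]1(C)[C@@H](Br)CC=C(C)C1=O | intermediate
21 | (10R,11S)-10-bromo-11-hydroxy enone (bromohydrin) | C(C[C@@H](Br)[C@@](C)(O)CC[C@H](O[Si](CC)(CC)CC)C(C)=C)[C@]1(C)[C@@H](Br)CC=C(C)C1=O | intermediate
22 | 11-O-triethylsilyl ether of 21 | C(C[C@@H](Br)[C@@](C)(O[Si](CC)(CC)CC)CC[C@H](O[Si](CC)(CC)CC)C(C)=C)[C@]1(C)[C@@H](Br)CC=C(C)C1=O | intermediate
23 | lithium C2 enolate (C2=C3) from conjugate reduction of 22 | C(C[C@@H](Br)[C@@](C)(O[Si](CC)(CC)CC)CC[C@H](O[Si](CC)(CC)CC)C(C)=C)[C@]1(C)[C@@H](Br)CCC(C)=C1O[Li] | intermediate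
24 | ring A enol triflate (C2–OTf, C2=C3) | C(C[C@@H](Br)[C@@](C)(O[Si](CC)(CC)CC)CC[C@H](O[Si](CC)(CC)CC)C(C)=C)[C@]1(C)[C@@H](Br)CCC(C)=C1OS(=O)(=O)C(F)(F)F | intermediate
25 | methyl 4-hydroxy-3-methylbenzoate | COC(=O)c1ccc(O)c(C)c1 | starting material
26 | methyl 3-methyl-4-(triisopropylsilyloxy)benzoate | COC(=O)c1ccc(O[Si](C(C)C)(C(C)C)C(C)C)c(C)c1 | intermediate
27 | methyl 3-(bromomethyl)-4-(triisopropylsilyloxy)benzoate | COC(=O)c1ccc(O[Si](C(C)C)(C(C)C)C(C)C)c(CBr)c1 | intermediate
28 | [5-(methoxycarbonyl)-2-(triisopropylsilyloxy)benzyl]zinc bromide | COC(=O)c1ccc(O[Si](C(C)C)(C(C)C)C(C)C)c(C[Zn]Br)c1 | intermediate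
29 | C1-benzylated ring A methyl ester (24 with OTf replaced by the aryl-CH2 group) | C(C[C@@H](Br)[C@@](C)(O[Si](CC)(CC)CC)CC[C@H](O[Si](CC)(CC)CC)C(C)=C)[C@]1(C)[C@@H](Br)CCC(C)=C1Cc1cc(C(=O)OC)ccc1O[Si](C(C)C)(C(C)C)C(C)C | intermediate
30 | carboxylic acid of 29 | C(C[C@@H](Br)[C@@](C)(O[Si](CC)(CC)CC)CC[C@H](O[Si](CC)(CC)CC)C(C)=C)[C@]1(C)[C@@H](Br)CCC(C)=C1Cc1cc(C(=O)O)ccc1O[Si](C(C)C)(C(C)C)C(C)C | intermediate
31 | seco acid (free C14–OH; 11-O-SiEt3; aryl O-Si(i-Pr)3) | C(C[C@@H](Br)[C@@](C)(O[Si](CC)(CC)CC)CC[C@H](O)C(C)=C)[C@]1(C)[C@@H](Br)CCC(C)=C1Cc1cc(C(=O)O)ccc1O[Si](C(C)C)(C(C)C)C(C)C | intermediate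
32 | mixed anhydride of 31 with 2-methyl-6-nitrobenzoic acid | C(C[C@@H](Br)[C@@](C)(O[Si](CC)(CC)CC)CC[C@H](O)C(C)=C)[C@]1(C)[C@@H](Br)CCC(C)=C1Cc1cc(C(=O)OC(=O)c2c(C)cccc2[N+](=O)[O-])ccc1O[Si](C(C)C)(C(C)C)C(C)C | intermediate
33 | macrolactone (15-membered; isopropenyl at C14; 6S,7S,10R,11S,14S) | CC1=C2Cc3cc(ccc3O[Si](C(C)C)(C(C)C)C(C)C)C(=O)O[C@H](C(C)=C)CC[C@](C)(O[Si](CC)(CC)CC)[C@H](Br)CC[C@]2(C)[C@@H](Br)CC1 | intermediate
34 | bis-silyl bromophycolide A (C15–Br; 11-O-SiEt3; aryl O-Si(i-Pr)3) | CC1=C2Cc3cc(ccc3O[Si](C(C)C)(C(C)C)C(C)C)C(=O)O[C@H](C(C)(C)Br)CC[C@](C)(O[Si](CC)(CC)CC)[C@H](Br)CC[C@]2(C)[C@@H](Br)CC1 | intermediate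
35 | bromophycolide A (6S,7S,10R,11S,14S) | CC1=C2Cc3cc(ccc3O)C(=O)O[C@H](C(C)(C)Br)CC[C@](C)(O)[C@H](Br)CC[C@]2(C)[C@@H](Br)CC1 | target

**Step count**

Total: 24 steps. Longest linear sequence: 17 steps (steps 6–16 and 19–24, from pent-4-ynoic acid); 16 steps from tiglic aldehyde.

**Steps most likely to fail**

Step 3 (key cycloaddition). The doubly substituted β-bromo enal may react too slowly, so that silyl transfer or stepwise addition–elimination at the C–Br carbon competes, or the catalyst may discriminate the enal faces poorly. The fallback uses auxiliary control in place of catalyst control and sets out from 1 and 5. The potassium dienolate of 1 (KOt-Bu, THF, −78 °C) is O-acylated with (R)-O-methylmandeloyl chloride to give (E)-2-methylbuta-1,3-dienyl (R)-2-methoxy-2-phenylacetate F1. Cycloaddition of F1 with 5 (BF3·OEt2, CH2Cl2, −78 °C, or thermal) under stacking control by the auxiliary (antipode of the auxiliary chosen to fit the required face) should give the mandelate-bearing cycloadduct F2, whose diastereomers can be separated. Wittig methylenation as in step 4 gives the vinyl mandelate F3, and i-Bu2AlH at −78 °C cleaves the ester, returning to the route at 8.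

Step 14 (epoxide opening). Bromide may attack the tertiary carbon C11 in an SN1-like opening, or the Lewis acidic medium may rearrange the epoxide to a ketone. The fallback sets out from 19 and forms the bromohydrin directly: N-bromosuccinimide in aqueous THF at 0 °C forms the bromonium ion of the (E)-C10=C11 alkene, which water opens at the tertiary carbon. This fixes Br at C10, OH at C11 and the anti relationship, but there is no facial control, so 21 would form together with the (10S,11R)-diastereomer of 21 F4, to be removed by chromatography; the route is rejoined at 21.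

Step 23 (late hydrobromination). The tertiary radical may be reduced instead of brominated, sulfonyl radicals may add to the alkene, or conversion may stall in the hindered macrocycle. The fallback sets out from 33 and replaces radical bromine transfer by hydration and ionic substitution. Mukaiyama-type hydration (Co(acac)2, PhSiH3, O2, i-PrOH, rt) should give the C15 tertiary alcohol F5. Me3SiBr in CH2Cl2 at −40 → 0 °C then exchanges the tertiary hydroxyl for bromide through the 1,3-dioxolan-2-ylium ion formed by participation of the neighbouring aroyl group, which bromide opens at C15 with C14 untouched; the route is rejoined at 34.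

Further compounds
F1 | step 3 | (E)-2-methylbuta-1,3-dienyl (R)-2-methoxy-2-phenylacetate | C=C/C(C)=C/OC(=O)[C@H](OC)c1ccccc1
F2 | step 3 | 6-bromo-1,3-dimethyl-2-[(R)-2-methoxy-2-phenylacetoxy]cyclohex-3-ene-1-carbaldehyde, ring configuration as 6 | O=C[C@]1(C)[C@@H](Br)CC=C(C)[C@@H]1OC(=O)[C@H](OC)c1ccccc1
F3 | step 3 | vinyl mandelate (formyl of F2 converted into CH=CH2) | C=C[C@]1(C)[C@@H](Br)CC=C(C)[C@@H]1OC(=O)[C@H](OC)c1ccccc1
F4 | step 14 | (10S,11R)-diastereomer of 21 | C(C[C@H](Br)[C@](C)(O)CC[C@H](O[Si](CC)(CC)CC)C(C)=C)[C@]1(C)[C@@H](Br)CC=C(C)C1=O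
F5 | step 23 | C15 tertiary alcohol of the macrolactone (33 with C(CH3)2OH at C14) | CC1=C2Cc3cc(ccc3O[Si](C(C)C)(C(C)C)C(C)C)C(=O)O[C@H](C(C)(C)O)CC[C@](C)(O[Si](CC)(CC)CC)[C@H](Br)CC[C@]2(C)[C@@H](Br)CC1
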